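**Plan**
1. After removal of the phenol protecting groups, the flavanone is cut at C2–C3. The unit O1–C2(H)–anisyl of ring C is read as a 4-methoxybenzyl (PMB) ether on a ring A oxygen; its benzylic C–H lies six atoms from C3 once C3 is the diazo carbon of an aryl diazomethyl ketone.
2. The diazo ketone goes back to an acetyl group. The biaryl bond between C6 of ring A and C3' of the flavone is then cut (Suzuki–Miyaura) into an iodoacetophenone and a flavone 3'-boronate.
3. Both halves come from phloroacetophenone. One side: bis-PMB ether, iodination, O-methylation. Other side: bis-benzyl ether, chalcone with 3-bromo-4-methoxybenzaldehyde, oxidative cyclisation, borylation.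
4. Forward order: flavone pyranone ring (step 6), biaryl union (step 8), diazo transfer (step 9), flavanone ring C by carbenoid C–H insertion (step 10), global deprotection (step 11).
5. Stereochemistry: the only stereocentre, C2 (S), is set in step 10 by a chiral dirhodium tetracarboxylate of divalent rhodium that selects one enantiotopic benzylic hydrogen; no later step touches C2.

Key step: step 10

Remark: the biaryl axis carries three ortho oxygen substituents and is taken to rotate freely at room temperature, so C2 is the sole stereogenic element.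
Remark: which antipode of the dirhodium catalyst leads to (2S) cannot be predicted with certainty; the required enantiomer of Rh2(PTTL)4, dirhodium tetrakis[N-phthaloyl-tert-leucinate], is chosen by a trial run.

**Route**

Step 1
Reactants: 1 2',4',6'-trihydroxyacetophenone (phloroacetophenone); 2 4-methoxybenzyl chloride
Product: 3 1-[2-hydroxy-4,6-bis(4-methoxybenzyloxy)phenyl]ethanone
Conditions: 2 (2.1 equiv), K2CO3, Bu4NI (cat.), DMF, rt to 50 °C
Reagents that add atoms: none
Why: Williamson etherification, in which two equivalents of the benzylic chloride alkylate the two hydroxyls not hydrogen-bonded to the acetyl carbonyl, the chelated one being the least nucleophilic, as in the standard bis-benzylation of phloroacetophenone.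

Step 2
Reactants: 3 1-[2-hydroxy-4,6-bis(4-methoxybenzyloxy)phenyl]ethanone
Product: 4 1-[2-hydroxy-3-iodo-4,6-bis(4-methoxybenzyloxy)phenyl]ethanone
Conditions: BnMe3N ICl2, NaHCO3, CH2Cl2/MeOH, rt
Reagents that add atoms: benzyltrimethylammonium dichloroiodate, C[N+](C)(C)Cc1ccccc1.Cl[I-]Cl
Why: Electrophilic aromatic iodination, in which the free chelated phenol directs the iodine to its ortho position C3 (also less hindered than C5 between two benzyloxy groups) while bicarbonate buffers the HCl and protects the PMB ethers, in line with the known 3-iodination of 2-hydroxy-4,6-dialkoxyacetophenones.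

Step 3
Reactants: 4 1-[2-hydroxy-3-iodo-4,6-bis(4-methoxybenzyloxy)phenyl]ethanone
Product: 5 1-[3-iodo-2-methoxy-4,6-bis(4-methoxybenzyloxy)phenyl]ethanone
Conditions: MeI, K2CO3, DMF, 40 °C
Reagents that add atoms: iodomethane, CI
Why: Williamson O-methylation, in which carbonate in DMF breaks the hydrogen bond of the hindered phenol and the small electrophile caps the oxygen that becomes the C5 oxygen of the flavanone, a group whose methyl C–H bonds are poor partners for a carbenoid.

Step 4
Reactants: 1 2',4',6'-trihydroxyacetophenone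
Product: 6 1-[2,4-bis(benzyloxy)-6-hydroxyphenyl]ethanone
Conditions: BnBr (2.1 equiv), K2CO3, DMF, rt to 60 °C
Reagents that add atoms: benzyl bromide, BrCc1ccccc1
Why: Williamson etherification with the same selectivity as in step 1, the hydroxyl chelated to the acetyl group staying free for the later ring closure of the flavone.

Step 5
Reactants: 6 1-[2,4-bis(benzyloxy)-6-hydroxyphenyl]ethanone; 7 3-bromo-4-methoxybenzaldehyde
Product: 8 (E)-1-[2,4-bis(benzyloxy)-6-hydroxyphenyl]-3-(3-bromo-4-methoxyphenyl)prop-2-en-1-one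
Conditions: KOH (aq.), EtOH/THF, rt; then dilute HCl
Reagents that add atoms: none
Why: Claisen–Schmidt (crossed aldol) condensation, in which the acetophenone enolate adds to the non-enolisable aldehyde and dehydration gives the conjugated E-enone, the aryl bromide and benzyl ethers being inert to hydroxide at room temperature.

Step 6
Reactants: 8 (E)-1-[2,4-bis(benzyloxy)-6-hydroxyphenyl]-3-(3-bromo-4-methoxyphenyl)prop-2-en-1-one
Product: 9 5,7-bis(benzyloxy)-2-(3-bromo-4-methoxyphenyl)-4H-chromen-4-one
Conditions: I2 (10 mol %), DMSO, 130 °C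
Reagents that add atoms: none
Why: Iodine-catalysed oxidative cyclisation of a 2'-hydroxychalcone in DMSO, in which oxa-Michael closure and iodination–elimination at C3 give the flavone while DMSO reoxidises iodide, conditions that benzyl ethers and aryl bromides routinely survive.

Step 7
Reactants: 9 5,7-bis(benzyloxy)-2-(3-bromo-4-methoxyphenyl)-4H-chromen-4-one
Product: 10 5,7-bis(benzyloxy)-2-[4-methoxy-3-(4,4,5,5-tetramethyl-1,3,2-dioxaborolan-2-yl)phenyl]-4H-chromen-4-one
Conditions: B2pin2, PdCl2(dppf) (5 mol %), KOAc, 1,4-dioxane, 90 °C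
Reagents that add atoms: bis(pinacolato)diboron, CC1(C)OB(OC1(C)C)B1OC(C)(C)C(C)(C)O1
Why: Miyaura borylation, in which zerovalent palladium inserts into the aryl C–Br bond and acetate-assisted transmetalation with the diboron reagent gives the pinacol boronate, the weak base suppressing biaryl homocoupling and leaving the flavone untouched.

Step 8
Reactants: 5 1-[3-iodo-2-methoxy-4,6-bis(4-methoxybenzyloxy)phenyl]ethanone; 10 5,7-bis(benzyloxy)-2-[4-methoxy-3-(4,4,5,5-tetramethyl-1,3,2-dioxaborolan-2-yl)phenyl]-4H-chromen-4-one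
Product: 11 1-{3-[5-(5,7-bis(benzyloxy)-4-oxo-4H-chromen-2-yl)-2-methoxyphenyl]-2-methoxy-4,6-bis(4-methoxybenzyloxy)phenyl}ethanone
Conditions: Pd(OAc)2 (5 mol %), SPhos (10 mol %), K3PO4, toluene/H2O, 90 °C
Reagents that add atoms: none
Why: Suzuki–Miyaura coupling, in which the electron-rich dialkylbiarylphosphine supports oxidative addition of zerovalent palladium to the di-ortho-substituted iodide and reductive elimination to the tri-ortho-substituted biaryl, phosphate being mild enough for the methyl ketone and the flavone.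

Step 9
Reactants: 11 1-{3-[5-(5,7-bis(benzyloxy)-4-oxo-4H-chromen-2-yl)-2-methoxyphenyl]-2-methoxy-4,6-bis(4-methoxybenzyloxy)phenyl}ethanone
Product: 13 2-diazo-1-{3-[5-(5,7-bis(benzyloxy)-4-oxo-4H-chromen-2-yl)-2-methoxyphenyl]-2-methoxy-4,6-bis(4-methoxybenzyloxy)phenyl}ethanone, via trifluoroacetyl ketone 12 (not isolated)
Conditions: LiN(SiMe3)2, THF, −78 °C; CF3CO2CH2CF3; cold 1 M HCl quench; then MsN3, Et3N, H2O (1 equiv), MeCN, rt
Reagents that add atoms: methanesulfonyl azide, CS(=O)(=O)N=[N+]=[N-] (the two diazo nitrogens of 13); 2,2,2-trifluoroethyl trifluoroacetate, O=C(OCC(F)(F)F)C(F)(F)F (the trifluoroacetyl group of 12 only, lost again on the way to 13)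
Why: Detrifluoroacetylative Regitz diazo transfer, in which Claisen trifluoroacetylation of the kinetic lithium enolate makes the methyl ketone a 1,3-diketone acidic enough to accept the diazo group from the sulfonyl azide with amine base, after which the trifluoroacetyl group leaves as the sulfonamide, so the flavone and the ethers meet only one equivalent of amide base at −78 °C.

Step 10
Reactants: 13 2-diazo-1-{3-[5-(5,7-bis(benzyloxy)-4-oxo-4H-chromen-2-yl)-2-methoxyphenyl]-2-methoxy-4,6-bis(4-methoxybenzyloxy)phenyl}ethanone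
Product: 14 (2S)-6-[5-(5,7-bis(benzyloxy)-4-oxo-4H-chromen-2-yl)-2-methoxyphenyl]-5-methoxy-7-(4-methoxybenzyloxy)-2-(4-methoxyphenyl)chroman-4-one
Conditions: Rh2(PTTL)4 (2 mol %), CH2Cl2, 4 Å MS, 0 °C to rt, slow addition of 13
Reagents that add atoms: none
Why: Loss of N2 from 13 at an axial site of the dirhodium carboxylate gives an electrophilic rhodium carbenoid at the future C3, which engages the benzylic C–H of the neighbouring PMB ether in a three-centre, hydride-transfer-like transition state so that C2–C3 and C3–H form together. The closest known reaction type is the dirhodium-catalysed intramolecular C–H insertion of 2-alkoxyaryl diazo ketones to chroman-4-ones, which includes benzyl ethers giving 2-arylchromanones under chiral carboxylate catalysis. Ring C closes as a six-membered dihydropyranone by 1,6-insertion, the carbenoid carbon bonding to the carbon that already carries O1 and the anisyl ring. C2 is set by the catalyst, whose phthalimido walls around the tert-leucinate ligands should differentiate the two enantiotopic benzylic hydrogens, the antipode that delivers (2S) being the one used. The step needs insertion to win over oxonium-ylide formation with benzyl shift to a 2-benzylbenzofuran-3-one and over attack on the C5 methoxy group; the benzylic C–H is activated by both the ether oxygen and the para methoxy group, methyl C–H bonds are far less reactive, and only this one benzyl ether lies within reach of the carbenoid.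

Step 11
Reactants: 14 (2S)-6-[5-(5,7-bis(benzyloxy)-4-oxo-4H-chromen-2-yl)-2-methoxyphenyl]-5-methoxy-7-(4-methoxybenzyloxy)-2-(4-methoxyphenyl)chroman-4-one
Product: 15 (2S)-6-[5-(5,7-dihydroxy-4-oxo-4H-chromen-2-yl)-2-methoxyphenyl]-5,7-dihydroxy-2-(4-methoxyphenyl)chroman-4-one (CNP0081547.1)
Conditions: BCl3 (excess), pentamethylbenzene, CH2Cl2, −78 to 0 °C; then aqueous work-up
Reagents that add atoms: none
Why: Lewis-acid ether cleavage, in which BCl3 ionises the benzyl and PMB ethers at low temperature while pentamethylbenzene traps the benzylic cations before they alkylate the phloroglucinol rings, and on warming the boron chelate between the C4 carbonyl and the C5 oxygen lets chloride remove that one methyl group, whereas the two unchelated anisole methyl ethers are not attacked and C2 should keep its S configuration in the cold.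

**Compound list**
1 | 2',4',6'-trihydroxyacetophenone (phloroacetophenone) | CC(=O)c1c(O)cc(O)cc1O | starting material
2 | 4-methoxybenzyl chloride | COc1ccc(CCl)cc1 | starting material
3 | 1-[2-hydroxy-4,6-bis(4-methoxybenzyloxy)phenyl]ethanone | CC(=O)c1c(O)cc(OCc2ccc(OC)cc2)cc1OCc1ccc(OC)cc1 | intermediate
4 | 1-[2-hydroxy-3-iodo-4,6-bis(4-methoxybenzyloxy)phenyl]ethanone | CC(=O)c1c(O)c(I)c(OCc2ccc(OC)cc2)cc1OCc1ccc(OC)cc1 | intermediate
5 | 1-[3-iodo-2-methoxy-4,6-bis(4-methoxybenzyloxy)phenyl]ethanone | CC(=O)c1c(OC)c(I)c(OCc2ccc(OC)cc2)cc1OCc1ccc(OC)cc1 | intermediate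
6 | 1-[2,4-bis(benzyloxy)-6-hydroxyphenyl]ethanone | CC(=O)c1c(O)cc(OCc2ccccc2)cc1OCc1ccccc1 | intermediate
7 | 3-bromo-4-methoxybenzaldehyde | COc1ccc(C=O)cc1Br | starting material
8 | (E)-1-[2,4-bis(benzyloxy)-6-hydroxyphenyl]-3-(3-bromo-4-methoxyphenyl)prop-2-en-1-one | O=C(/C=C/c1ccc(OC)c(Br)c1)c1c(O)cc(OCc2ccccc2)cc1OCc1ccccc1 | intermediate
9 | 5,7-bis(benzyloxy)-2-(3-bromo-4-methoxyphenyl)-4H-chromen-4-one | COc1ccc(-c2cc(=O)c3c(OCc4ccccc4)cc(OCc4ccccc4)cc3o2)cc1Br | intermediate
10 | 5,7-bis(benzyloxy)-2-[4-methoxy-3-(4,4,5,5-tetramethyl-1,3,2-dioxaborolan-2-yl)phenyl]-4H-chromen-4-one | COc1ccc(-c2cc(=O)c3c(OCc4ccccc4)cc(OCc4ccccc4)cc3o2)cc1B1OC(C)(C)C(C)(C)O1 | intermediate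
11 | 1-{3-[5-(5,7-bis(benzyloxy)-4-oxo-4H-chromen-2-yl)-2-methoxyphenyl]-2-methoxy-4,6-bis(4-methoxybenzyloxy)phenyl}ethanone | CC(=O)c1c(OC)c(-c2cc(-c3cc(=O)c4c(OCc5ccccc5)cc(OCc5ccccc5)cc4o3)ccc2OC)c(OCc2ccc(OC)cc2)cc1OCc1ccc(OC)cc1 | intermediate
12 | 1-{3-[5-(5,7-bis(benzyloxy)-4-oxo-4H-chromen-2-yl)-2-methoxyphenyl]-2-methoxy-4,6-bis(4-methoxybenzyloxy)phenyl}-4,4,4-trifluorobutane-1,3-dione | O=C(CC(=O)C(F)(F)F)c1c(OC)c(-c2cc(-c3cc(=O)c4c(OCc5ccccc5)cc(OCc5ccccc5)cc4o3)ccc2OC)c(OCc2ccc(OC)cc2)cc1OCc1ccc(OC)cc1 | intermediate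
13 | 2-diazo-1-{3-[5-(5,7-bis(benzyloxy)-4-oxo-4H-chromen-2-yl)-2-methoxyphenyl]-2-methoxy-4,6-bis(4-methoxybenzyloxy)phenyl}ethanone | [N-]=[N+]=CC(=O)c1c(OC)c(-c2cc(-c3cc(=O)c4c(OCc5ccccc5)cc(OCc5ccccc5)cc4o3)ccc2OC)c(OCc2ccc(OC)cc2)cc1OCc1ccc(OC)cc1 | intermediate
14 | (2S)-6-[5-(5,7-bis(benzyloxy)-4-oxo-4H-chromen-2-yl)-2-methoxyphenyl]-5-methoxy-7-(4-methoxybenzyloxy)-2-(4-methoxyphenyl)chroman-4-one | COc1ccc([C@@H]2CC(=O)c3c(cc(OCc4ccc(OC)cc4)c(-c4cc(-c5cc(=O)c6c(OCc7ccccc7)cc(OCc7ccccc7)cc6o5)ccc4OC)c3OC)O2)cc1 | intermediate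
15 | (2S)-6-[5-(5,7-dihydroxy-4-oxo-4H-chromen-2-yl)-2-methoxyphenyl]-5,7-dihydroxy-2-(4-methoxyphenyl)chroman-4-one | COc1ccc([C@@H]2CC(=O)c3c(cc(O)c(-c4cc(-c5cc(=O)c6c(O)cc(O)cc6o5)ccc4OC)c3O)O2)cc1 | target

**Count and risks**
Total steps: 11. Longest linear sequence: 8 steps (steps 4 to 11, from phloroacetophenone through the flavone half).

Step 10. The carbenoid may be drained by oxonium-ylide formation at the benzyloxy oxygen followed by benzyl migration, or the catalyst may distinguish the two benzylic hydrogens poorly. The fallback replaces the carbenoid by an asymmetric conjugate addition; it sets out from 5 and returns at 14. MgBr2·OEt2 (toluene/Et2O, rt to 60 °C) should cleave only the PMB ether chelated to the acetyl carbonyl and give 1-[6-hydroxy-3-iodo-2-methoxy-4-(4-methoxybenzyloxy)phenyl]ethanone F1. N,N-Dimethylformamide dimethyl acetal (toluene, 90 °C) should convert it into (E)-3-(dimethylamino)-1-[6-hydroxy-3-iodo-2-methoxy-4-(4-methoxybenzyloxy)phenyl]prop-2-en-1-one F2, which should close in warm acetic acid to 6-iodo-5-methoxy-7-(4-methoxybenzyloxy)-4H-chromen-4-one F3. Suzuki–Miyaura coupling of F3 with 10 under the conditions of step 8 should give 5,7-bis(benzyloxy)-2-{4-methoxy-3-[5-methoxy-7-(4-methoxybenzyloxy)-4-oxo-4H-chromen-6-yl]phenyl}-4H-chromen-4-one F4. Addition of 4-methoxyphenylboronic acid to the unsubstituted C2 of F4 with palladium bis(trifluoroacetate), Pd(OCOCF3)2, and a chiral tert-butyl pyridine–oxazoline ligand (NH4PF6, H2O, ClCH2CH2Cl, 60 °C) would then give 14; the ligand antipode is chosen for (2S), and the 2-aryl-substituted flavone enone is far less reactive.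

Step 11. The Lewis acid may open ring C at the anisyl-stabilised C2–O1 bond and so erode the configuration at C2, or the chelated methyl group may be lost incompletely. The fallback separates the two tasks and uses different mechanisms; it sets out from 14 and returns at 15. Hydrogenolysis (H2, Pd/C, EtOAc/THF, rt) should remove the two benzyl groups and the PMB group under neutral conditions and give (2S)-6-[5-(5,7-dihydroxy-4-oxo-4H-chromen-2-yl)-2-methoxyphenyl]-7-hydroxy-5-methoxy-2-(4-methoxyphenyl)chroman-4-one F5. Magnesium-chelate-assisted demethylation with MgI2·OEt2 (THF, rt to 50 °C), in which iodide attacks only the methyl group held between C4=O and O5, would then give 15.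

Step 9. The amide base or the enolate may add to the flavone, or the twisted, di-ortho-substituted aryl ketone enolate may be C-acylated incompletely, leaving ketone that cannot take up the diazo group. The fallback avoids strong base; it sets out from 11 and returns at 13. Me3SiOSO2CF3/Et3N (CH2Cl2, 0 °C) should give the silyl enol ether 5,7-bis(benzyloxy)-2-{4-methoxy-3-[2-methoxy-4,6-bis(4-methoxybenzyloxy)-3-(1-trimethylsilyloxyethenyl)phenyl]phenyl}-4H-chromen-4-one F6. N-Bromosuccinimide (THF, −78 °C) should convert it into 2-bromo-1-{3-[5-(5,7-bis(benzyloxy)-4-oxo-4H-chromen-2-yl)-2-methoxyphenyl]-2-methoxy-4,6-bis(4-methoxybenzyloxy)phenyl}ethanone F7. N,N'-Ditosylhydrazine with DBU (THF, 0 °C), by N-alkylation and double sulfinate elimination, would then give 13.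

**Further compounds**
F1 | step 10 | 1-[6-hydroxy-3-iodo-2-methoxy-4-(4-methoxybenzyloxy)phenyl]ethanone | CC(=O)c1c(OC)c(I)c(OCc2ccc(OC)cc2)cc1O
F2 | step 10 | (E)-3-(dimethylamino)-1-[6-hydroxy-3-iodo-2-methoxy-4-(4-methoxybenzyloxy)phenyl]prop-2-en-1-one | CN(C)/C=C/C(=O)c1c(OC)c(I)c(OCc2ccc(OC)cc2)cc1O
F3 | step 10 | 6-iodo-5-methoxy-7-(4-methoxybenzyloxy)-4H-chromen-4-one | COc1ccc(COc2cc3occc(=O)c3c(OC)c2I)cc1
F4 | step 10 | 5,7-bis(benzyloxy)-2-{4-methoxy-3-[5-methoxy-7-(4-methoxybenzyloxy)-4-oxo-4H-chromen-6-yl]phenyl}-4H-chromen-4-one | COc1ccc(COc2cc3occc(=O)c3c(OC)c2-c2cc(-c3cc(=O)c4c(OCc5ccccc5)cc(OCc5ccccc5)cc4o3)ccc2OC)cc1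
F5 | step 11 | (2S)-6-[5-(5,7-dihydroxy-4-oxo-4H-chromen-2-yl)-2-methoxyphenyl]-7-hydroxy-5-methoxy-2-(4-methoxyphenyl)chroman-4-one | COc1ccc([C@@H]2CC(=O)c3c(cc(O)c(-c4cc(-c5cc(=O)c6c(O)cc(O)cc6o5)ccc4OC)c3OC)O2)cc1
F6 | step 9 | 5,7-bis(benzyloxy)-2-{4-methoxy-3-[2-methoxy-4,6-bis(4-methoxybenzyloxy)-3-(1-trimethylsilyloxyethenyl)phenyl]phenyl}-4H-chromen-4-one | C=C(O[Si](C)(C)C)c1c(OC)c(-c2cc(-c3cc(=O)c4c(OCc5ccccc5)cc(OCc5ccccc5)cc4o3)ccc2OC)c(OCc2ccc(OC)cc2)cc1OCc1ccc(OC)cc1
F7 | step 9 | 2-bromo-1-{3-[5-(5,7-bis(benzyloxy)-4-oxo-4H-chromen-2-yl)-2-methoxyphenyl]-2-methoxy-4,6-bis(4-methoxybenzyloxy)phenyl}ethanone | BrCC(=O)c1c(OC)c(-c2cc(-c3cc(=O)c4c(OCc5ccccc5)cc(OCc5ccccc5)cc4o3)ccc2OC)c(OCc2ccc(OC)cc2)cc1OCc1ccc(OC)cc1
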